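The numbers of this flask were drawn at random within sensible limits; the result is computed.

I began with the easy step: what the charge of J loses at once.

J 0.20 M; D 0.0200 M; Z 2.5 mol%; time 25 min

    J + Z → J.Z (k1 = 0.13 /M/min)
    J + Q → X + Q, rate k2*[Q]*[J] (k2 = 2.7 /M/min)
    D + J → D.J (k3 = 3.5 /M/min)
    X + Q → J + Q, rate k4*[Q] as long as [X] is above zero (k4 = 0.13 /min)
    J + Z → Q + X (k5 = 2.0 /M/min)

- average number of monomer units in a chain (chains begun, living or dead) at 25 min
- part of the J that has reacted at 25 min

- the average divides the monomer in chains by the number of chains begun, living and dead together
- run time (flask): 25 min

I counted everything as a fraction of the J charged. With J at its charge, D had a half-life of 0.99 min and Z one of 1.63 min, both far shorter than the run . So I let D take 10.0 % and Z take 2.50 % at the outset, which left a head of 87.5 % of J. Of Z, 93.9 % went to living ends, so the ends stood at 2.35 %.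

That was the early end. At the late end, growth and unzipping both carry Q, so Q fell out of their balance. That gave 24.1 % of the charge. This is the floor: the part of J where growth and unzipping balance, equal to the unzipping constant over the growth constant times the charge of J. Told as a concentration, its usual name is the equilibrium monomer concentration.

To join the ends, I let the excess of J over the floor decay pseudo-first-order. Its time was 78.9 min, longer than the run, so I expected J well above the floor. This first join gave J 70.3 %.

But the ends were not there at the start. They arrived over Z's mean life, 2.35 min. Taking that off the run gave J 71.7 %, so c came to 28.3 %.

A second doubt: c counts the J taken by D, and chains do not hold it. Without that part and J.Z, X came to 18.2 %, and dividing by the ends gave dp 7.74.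

The forecast gave dp 7.3 (6.6 to 8) and c 28 % (26 % to 31 %), saying that “J relaxes slowly toward its propagation–depropagation floor”. Its c was close to mine, and its dp lay below mine.

The flask gave dp 7.73 and c 28.3 %. Left ten times as long, this flask held J at 26.8 %, still above the floor of 24.1 %. For the neighbour charged with 0.80 M of J, I reckoned a floor of 6.02 %, a head of 95.0 %, a decay time of 19.7 min and a lag of 0.587 min. The same join put its J at 31.8 %. That neighbour held J at 31.8 %.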